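**Retrosynthetic overview**

1. Target 22 is a 20-membered bis(bibenzyl) with two diaryl ether links: ring A (1,4-linked, ether O para to its CH2, OH ortho to that O), ring B (1,3-linked), ring C (1,4-linked), ring D (1,3-linked, OH para to its CH2). The strategy rests on the B–C bridge ArB–CH2–CH2–ArC: both of its carbons are benzylic, so a sulfur atom can be placed between them to close the ring and then be cut out.
2. 22 ⇐ (O-demethylation, hydrogenation) macrocyclic stilbene 19 ⇐ Ramberg–Bäcklund contraction of the 21-membered dibenzylic sulfone 16, which forms the C–C bond of the B–C bridge with loss of SO2.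
3. 16 ⇐ sulfide 14 ⇐ open-chain bis(benzyl bromide) 13 + Na2S (double SN2, the only ring closure from an open chain).
4. 13 ⇐ A–D bibenzyl diester 11 ⇐ Wittig/hydrogenation of phosphonium salt 8 (rings A–B) with aldehyde 3 (rings C–D); each diaryl ether comes from an SNAr reaction (1 + 2 and 4 + 5).
5. Ring order: the macrocycle is the only ring made; it is closed as a 21-membered thioether (step 9) and contracted to the 20-membered carbocycle (step 11).

Key step: step 11

Remark on the chemistry: the target has no stereogenic centre and its 20-membered ring is assumed to be conformationally mobile, so there is no configuration to set. The alkene geometry of 10 and 19 is removed by hydrogenation.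

**Route**

Step 1
Reactants: 1 isovanillin (3-hydroxy-4-methoxybenzaldehyde); 2 methyl 4-fluorobenzoate
Product: 3 methyl 4-(5-formyl-2-methoxyphenoxy)benzoate (rings C–D)
Conditions: K2CO3, DMAc, 140 °C
Reagents that add atoms: none
Why: SNAr addition–elimination of the isovanillin phenoxide at the fluoride para to the ester, whose carbonyl stabilises the Meisenheimer intermediate, should give the diaryl ether while the aldehyde is untouched by carbonate.

Step 2
Reactants: 4 methyl 3-hydroxybenzoate; 5 4-fluoro-3-methoxybenzaldehyde
Product: 6 methyl 3-(4-formyl-2-methoxyphenoxy)benzoate (rings A–B)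
Conditions: K2CO3, DMF, 110 °C
Reagents that add atoms: none
Why: SNAr of the phenoxide of 4 at the fluoride para to the formyl group, a strongly activated position, should place the ether oxygen of ring A para to the future benzylic carbon and ortho to OMe.

Step 3
Reactants: 6 methyl 3-(4-formyl-2-methoxyphenoxy)benzoate
Product: 7 methyl 3-[4-(hydroxymethyl)-2-methoxyphenoxy]benzoate
Conditions: NaBH4, MeOH/THF, 0 °C
Reagents that add atoms: none
Why: Chemoselective borohydride reduction, since NaBH4 reduces the aryl aldehyde far faster than the aryl methyl ester at 0 °C.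

Step 4
Reactants: 7 methyl 3-[4-(hydroxymethyl)-2-methoxyphenoxy]benzoate
Product: 8 {[3-methoxy-4-(3-methoxycarbonylphenoxy)phenyl]methyl}triphenylphosphonium bromide
Conditions: PPh3·HBr, MeCN, reflux
Reagents that add atoms: triphenylphosphine hydrobromide, [Br-].c1ccc(cc1)[PH+](c1ccccc1)c1ccccc1
Why: Acid-promoted substitution of the benzylic hydroxyl (ionisation is helped by the para aryloxy group) by triphenylphosphine is the established one-flask conversion of benzylic alcohols into benzylphosphonium bromides.

Step 5
Reactants: 8 {[3-methoxy-4-(3-methoxycarbonylphenoxy)phenyl]methyl}triphenylphosphonium bromide; 3 methyl 4-(5-formyl-2-methoxyphenoxy)benzoate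
Product: 10 methyl 3-(2-methoxy-4-{2-[4-methoxy-3-(4-methoxycarbonylphenoxy)phenyl]ethenyl}phenoxy)benzoate (E/Z mixture), via phosphonium ylide 9 (not isolated)
Conditions: K2CO3, 18-crown-6 (cat.), CH2Cl2, reflux
Reagents that add atoms: none
Why: Wittig olefination under solid–liquid phase-transfer conditions, in which the semi-stabilised benzylic ylide condenses with the aryl aldehyde to an E/Z stilbene mixture while both methyl esters are inert to carbonate.

Step 6
Reactants: 10 stilbene diester (E/Z mixture)
Product: 11 methyl 3-(2-methoxy-4-{2-[4-methoxy-3-(4-methoxycarbonylphenoxy)phenyl]ethyl}phenoxy)benzoate (A–D bibenzyl diester)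
Conditions: H2 (1 atm), 10% Pd/C, EtOAc, rt
Reagents that add atoms: none
Why: Heterogeneous catalytic hydrogenation saturates the stilbene C=C of both isomers to one bibenzyl and leaves esters and diaryl ethers alone.

Step 7
Reactants: 11 A–D bibenzyl diester
Product: 12 [3-(4-{2-[3-(4-(hydroxymethyl)phenoxy)-4-methoxyphenyl]ethyl}-2-methoxyphenoxy)phenyl]methanol (bis-benzylic diol)
Conditions: LiAlH4, THF, 0 °C to rt; aqueous work-up
Reagents that add atoms: none
Why: Hydride reduction of both aryl methyl esters to the primary benzylic alcohols, with no other reducible group present.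

Step 8
Reactants: 12 bis-benzylic diol
Product: 13 1-[3-(bromomethyl)phenoxy]-4-{2-[3-(4-(bromomethyl)phenoxy)-4-methoxyphenyl]ethyl}-2-methoxybenzene (bis(benzyl bromide))
Conditions: PBr3, CH2Cl2, 0 °C
Reagents that add atoms: phosphorus tribromide, BrP(Br)Br
Why: Activation of each benzylic alcohol as a phosphite ester and SN2 displacement by bromide is the standard route to benzyl bromides; the aryl methyl ethers are not touched at 0 °C.

Step 9
Reactants: 13 bis(benzyl bromide)
Product: 14 21-membered thiacyclophane (cyclic sulfide in which S joins the benzylic CH2 of ring B to the benzylic CH2 of ring C)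
Conditions: Na2S·9H2O, THF/EtOH/H2O, rt, high dilution (slow simultaneous addition of both components)
Reagents that add atoms: sodium sulfide (as nonahydrate), [Na+].[Na+].[S-2]
Why: Double SN2 thioetherification of two benzylic bromides by sulfide, the second displacement being a 21-exo-tet closure by a very soft, fast nucleophile, is a dependable macrocyclisation under pseudo-dilution.

Step 10
Reactants: 14 21-membered thiacyclophane
Product: 16 21-membered dibenzylic sulfone macrocycle (S,S-dioxide of 14), via macrocyclic sulfoxide 15 (not isolated)
Conditions: mCPBA (2.2 equiv), CH2Cl2, 0 °C to rt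
Reagents that add atoms: meta-chloroperoxybenzoic acid, OOC(=O)c1cccc(Cl)c1
Why: Two successive electrophilic oxygen transfers from the peracid to sulfur (sulfide to sulfoxide to sulfone) are much faster than any oxidation of the aryl ether rings.

Step 11
Reactants: 16 21-membered dibenzylic sulfone macrocycle
Product: 19 20-membered macrocyclic stilbene dimethyl ether (Z isomer drawn), via alpha-bromo sulfone 17 (not isolated), via episulfone 18 (not isolated)
Conditions: BrCl2C–CCl2Br, KOH/Al2O3, t-BuOH/THF, rt to 50 °C
Reagents that add atoms: none
Why: KOH on alumina deprotonates a benzylic carbon alpha to sulfur in 16 (the ring-B side is expected to be slightly more acidic), and the carbanion takes bromine from 1,2-dibromotetrachloroethane by halophilic attack, releasing tetrachloroethene and bromide and giving 17. Deprotonation at the other benzylic alpha carbon and intramolecular 1,3-displacement of bromide (3-exo-tet) closes the thiirane 1,1-dioxide 18, which loses SO2 cheletropically; this joins the two benzylic carbons of the B–C bridge as C=C and contracts the 21-membered ring to the 20-membered carbocycle. This is the Ramberg–Bäcklund reaction in its one-flask in situ halogenation form, whose closest precedent is the conversion of open-chain and macrocyclic dibenzylic sulfones into stilbenes and cyclophane alkenes. No stereocentre survives: the two transient stereocentres of 18 become only alkene geometry, and Z, E or a mixture serves equally because step 12 saturates the bond. The selectivity needed is bromination at carbon alpha to sulfur and nowhere on the four electron-rich aryl ether rings; it is secured because the bromine donor reacts only with carbanions and is not an electrophile toward neutral arenes, and which alpha carbon is brominated does not matter since both paths meet at 18. Monobromination is favoured because 1,3-elimination of a benzylic alpha-bromo sulfone should outrun a second deprotonation and bromination.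

Step 12
Reactants: 19 20-membered macrocyclic stilbene dimethyl ether
Product: 20 20-membered bis(bibenzyl) dimethyl ether (saturated macrocycle, OMe on rings A and D)
Conditions: H2 (1 atm), 10% Pd/C, EtOAc/THF, rt
Reagents that add atoms: none
Why: Catalytic hydrogenation of the stilbene double bond converges either alkene geometry on the saturated B–C bridge without touching the diaryl ethers.

Step 13
Reactants: 20 20-membered bis(bibenzyl) dimethyl ether
Product: 22 target bis(bibenzyl) diphenol CNP0329842.0, via bis(dibromoboryl) ether 21 (not isolated)
Conditions: BBr3, CH2Cl2, −78 °C to rt; then H2O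
Reagents that add atoms: none
Why: Lewis acid-mediated O-demethylation, in which boron coordinates each methoxy oxygen and bromide attacks the methyl carbon by SN2; the diaryl ether C–O bonds have no sp3 carbon to attack and remain, and the aryloxyboron species are hydrolysed on work-up.

**Compound list**

1 | isovanillin (3-hydroxy-4-methoxybenzaldehyde) | O=Cc1ccc(OC)c(O)c1 | starting material
2 | methyl 4-fluorobenzoate | COC(=O)c1ccc(F)cc1 | starting material
3 | methyl 4-(5-formyl-2-methoxyphenoxy)benzoate | COC(=O)c1ccc(cc1)Oc1cc(C=O)ccc1OC | intermediate
4 | methyl 3-hydroxybenzoate | COC(=O)c1cccc(O)c1 | starting material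
5 | 4-fluoro-3-methoxybenzaldehyde | COc1cc(C=O)ccc1F | starting material
6 | methyl 3-(4-formyl-2-methoxyphenoxy)benzoate | COC(=O)c1cccc(c1)Oc1ccc(C=O)cc1OC | intermediate
7 | methyl 3-[4-(hydroxymethyl)-2-methoxyphenoxy]benzoate | COC(=O)c1cccc(c1)Oc1ccc(CO)cc1OC | intermediate
8 | {[3-methoxy-4-(3-methoxycarbonylphenoxy)phenyl]methyl}triphenylphosphonium bromide | COC(=O)c1cccc(c1)Oc1ccc(C[P+](c2ccccc2)(c2ccccc2)c2ccccc2)cc1OC.[Br-] | intermediate
9 | phosphonium ylide of 8 (benzylidene triphenylphosphorane) | COC(=O)c1cccc(c1)Oc1ccc(C=P(c2ccccc2)(c2ccccc2)c2ccccc2)cc1OC | intermediate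
10 | methyl 3-(2-methoxy-4-{2-[4-methoxy-3-(4-methoxycarbonylphenoxy)phenyl]ethenyl}phenoxy)benzoate, E/Z mixture (geometry left open in the SMILES) | COC(=O)c1cccc(c1)Oc1ccc(C=Cc2ccc(OC)c(c2)Oc2ccc(cc2)C(=O)OC)cc1OC | intermediate
11 | methyl 3-(2-methoxy-4-{2-[4-methoxy-3-(4-methoxycarbonylphenoxy)phenyl]ethyl}phenoxy)benzoate | COC(=O)c1cccc(c1)Oc1ccc(CCc2ccc(OC)c(c2)Oc2ccc(cc2)C(=O)OC)cc1OC | intermediate
12 | [3-(4-{2-[3-(4-(hydroxymethyl)phenoxy)-4-methoxyphenyl]ethyl}-2-methoxyphenoxy)phenyl]methanol | OCc1cccc(c1)Oc1ccc(CCc2ccc(OC)c(c2)Oc2ccc(CO)cc2)cc1OC | intermediate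
13 | 1-[3-(bromomethyl)phenoxy]-4-{2-[3-(4-(bromomethyl)phenoxy)-4-methoxyphenyl]ethyl}-2-methoxybenzene | BrCc1cccc(c1)Oc1ccc(CCc2ccc(OC)c(c2)Oc2ccc(CBr)cc2)cc1OC | intermediate
14 | 21-membered thiacyclophane (sulfide between the benzylic carbons of rings B and C) | S1Cc2cccc(c2)Oc2ccc(cc2OC)CCc2ccc(OC)c(c2)Oc2ccc(C1)cc2 | intermediate
15 | macrocyclic sulfoxide of 14 (racemic at sulfur) | O=S1Cc2cccc(c2)Oc2ccc(cc2OC)CCc2ccc(OC)c(c2)Oc2ccc(C1)cc2 | intermediate
16 | 21-membered dibenzylic sulfone macrocycle | O=S1(=O)Cc2cccc(c2)Oc2ccc(cc2OC)CCc2ccc(OC)c(c2)Oc2ccc(C1)cc2 | intermediate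
17 | alpha-bromo sulfone (racemic; drawn brominated at the ring-B benzylic carbon, the ring-C regioisomer leads to the same episulfone) | O=S1(=O)C(Br)c2cccc(c2)Oc2ccc(cc2OC)CCc2ccc(OC)c(c2)Oc2ccc(C1)cc2 | intermediate
18 | macrocycle-fused episulfone (2,3-diaryl thiirane 1,1-dioxide; cis, racemic, one enantiomer drawn) | O=S1(=O)[C@H]3c2cccc(c2)Oc2ccc(cc2OC)CCc2ccc(OC)c(c2)Oc2ccc([C@@H]13)cc2 | intermediate
19 | 20-membered macrocyclic stilbene dimethyl ether (Z drawn; E or a mixture is equally usable) | COc1cc2ccc1Oc1cccc(c1)/C=C\c1ccc(cc1)Oc1cc(ccc1OC)CC2 | intermediate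
20 | 20-membered bis(bibenzyl) dimethyl ether | COc1cc2ccc1Oc1cccc(c1)CCc1ccc(cc1)Oc1cc(ccc1OC)CC2 | intermediate
21 | bis(dibromoboryl) ether of the target | BrB(Br)Oc1cc2ccc1Oc1cccc(c1)CCc1ccc(cc1)Oc1cc(ccc1OB(Br)Br)CC2 | intermediate
22 | target bis(bibenzyl) diphenol CNP0329842.0 (no stereocentre) | Oc1cc2ccc1Oc1cccc(c1)CCc1ccc(cc1)Oc1cc(ccc1O)CC2 | target

**Step count**

Total: 13 steps. Longest linear sequence: 12 steps (steps 2 to 13, from 4 and 5 to 22); step 1 supplies the second fragment.

**Steps most likely to fail**

Step 11 (Ramberg–Bäcklund contraction). A second bromination at a benzylic carbon may occur before the 1,3-elimination, or the macrocycle may react sluggishly on the solid base, so the episulfone is not formed cleanly. Fallback: the route leaves from sulfone 16 and uses photochemical sulfone extrusion (254 nm, degassed benzene, high dilution). Benzylic C–S homolysis, loss of SO2 and recombination of the benzylic radical pair held within the same molecule should give the saturated macrocycle directly, so the route is rejoined at 20 and step 12 is not needed. This fallback makes no compound outside the list (F0).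

Step 9 (sulfide macrocyclisation). Intermolecular thioether formation to oligomers may outrun the 21-membered closure, and the para-aryloxybenzyl bromide may solvolyse in the aqueous alcohol. Fallback: the route leaves from diol 12. Oxidation with MnO2 in CH2Cl2 should give 3-(4-{2-[3-(4-formylphenoxy)-4-methoxyphenyl]ethyl}-2-methoxyphenoxy)benzaldehyde F1. Intramolecular McMurry coupling of the two aryl aldehydes (TiCl4, Zn, THF, reflux, slow addition) then closes the 20-membered ring directly as the stilbene, and the route is rejoined at 19.

Step 1 (SNAr on methyl 4-fluorobenzoate). Addition to the weakly activated fluoride may be slow at temperatures the aldehyde tolerates, and the phenoxide may instead dealkylate the methyl ester. Fallback: the route leaves from 1 and forms the same C–O bond by a copper-catalysed Ullmann ether coupling with methyl 4-bromobenzoate (CuI, N,N-dimethylglycine, Cs2CO3, dioxane, 90 °C), which does not depend on activation of the ring toward addition; the route is rejoined at 3. This fallback makes no compound outside the list (F0).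

**Further compounds**

F0 | step 11 | none | none
F1 | step 9 | 3-(4-{2-[3-(4-formylphenoxy)-4-methoxyphenyl]ethyl}-2-methoxyphenoxy)benzaldehyde | O=Cc1cccc(c1)Oc1ccc(CCc2ccc(OC)c(c2)Oc2ccc(C=O)cc2)cc1OC
F0 | step 1 | none | none
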